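Two late percentages that nearly match look like proof that the charge does not matter, and that is the trap: at 120 min the autumn run shows 59% over-reaction product and the spring run 57%, yet each reading scatters by 1.5 percentage points.

| flask | substrate | remark | time |
|---|---|---|---|
| autumn | 0.067 M | run made earlier |  |
| spring | 0.15 M | run made earlier |  |
| flask | 0.10 M |  | 1.5 h |

| run | time / min | over-reaction product / % | ring / % | open dimer / % | substrate / % |
|---|---|---|---|---|---|
| autumn | 20.0 | 14 | 14 | 11 | 37 |
| autumn | 40.0 | 28 | 8 | 12 | 27 |
| autumn | 50.0 | 37 | 3 | 9 | 23 |
| autumn | 80.0 | 50 | 3 | 9 | 17 |
| autumn | 90.0 | 55 | 6 | 11 | 14 |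
| autumn | 120 | 59 | 5 | 6 | 10 |
| spring | 8.00 | 4 | 8 | 17 | 56 |
| spring | 20.0 | 12 | 10 | 23 | 33 |
| spring | 40.0 | 26 | 5 | 22 | 23 |
| spring | 60.0 | 36 | 5 | 20 | 19 |
| spring | 80.0 | 43 | 5 | 15 | 18 |
| spring | 120 | 57 | 0 | 11 | 12 |

(each reading ± 1.5 percentage points)

1. where most of what was charged as substrate, at 1.5 h is found (ring / over-reaction product / open dimer / substrate)
2. the largest share itself, whichever of these holds it, in percent of the substrate charged

- in percentages every species weighs as the substrate in it: one open dimer counts as two
- the analysis behind the earlier runs scatters by 1.5 percentage points, standard deviation
- a reading or a percentage of substrate is of its free form alone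

The species is not in dispute: in the autumn run at 90.0 min, over-reaction product stands at 55%, more than substrate at 14%. The share is.

One chemist holds a single clock (first-order behaviour): a percentage at a given time ignores the charge. The autumn run is read at the asked time, so its 55% is her figure for the flask.

The other answers that open dimer pairs two substrates, so a bigger charge should behave differently. At 80.0 min the spring run holds 15% open dimer, more than the autumn run's 9%, and 43% over-reaction product, less than its 50%. That pair gives 8.7 points as the dilution slope, the points of over-reaction product lost at a fixed time per unit of the natural logarithm of the charge.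

I side with him: down that slope from the autumn reading, the flask holds 51.5%.

The forecast says over-reaction product at 50%, a little below my figure: “The percentage depends only weakly on concentration”.

The flask gives over-reaction product at 50.0%, which is 1.5 points under my figure and 5 points under hers.

    substrate ⇌ ring (K = 31.0, k = 0.0200 min⁻¹)
    2 substrate ⇌ open dimer (K = 8.80 M⁻¹, k = 0.150 M⁻¹ min⁻¹)
    substrate ⇌ dormant form (K = 0.950, k = 0.0250 min⁻¹)
    ring → over-reaction product (k = 0.0880 min⁻¹)

Her clock still has its region: at 1.5 h, over-reaction product stays within 5 points of this flask's value for charges between 0.0344 M and 0.195 M, so across that span this flask's own percentage serves for any charge to that margin. A neighbour flask, charged with 0.25 M and read at the same time, stands beyond that region. The dilution slope of 8.7 points, applied from the flask's 50.0% over the ratio of the charges, gives 42.1%. That neighbour holds open dimer at 20.7%, against 10.9% in the flask, and over-reaction product at 42.8%.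

The data are calculated with constants of no real substance; noise was put on by code.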